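The numbers of this flask were chosen freely; the rest is arithmetic.

solid substrate 0.10 M; gas phase 43 mM (held); protic impurity 0.100 M; time 15 h

    starting material + dissolved gas → product (k1 = 3.2 M⁻¹ h⁻¹)
    starting material + protic impurity → quenched substrate (k2 = 0.18 M⁻¹ h⁻¹)
    solid substrate ⇌ starting material, rate k3*(cs3 - [starting material]) while solid is left; crystals form when [starting material] > cs3 (cs3 = 0.10 M, k3 = 0.070 h⁻¹)
    starting material ⇌ dormant form (K4 = 15, k4 = 0.15 h⁻¹)
    gas phase ⇌ dissolved gas, rate k5*(csat - [dissolved gas]) (k5 = 0.30 h⁻¹, csat = 43 mM)

- solid, in amounts per volume of the solution: solid substrate
- at the start none of the gas is dissolved
- at the start none of the solid substrate is in solution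
- run time (flask): 15 h

1. amount of product at 15 h, in percent of the solid substrate charged
2. concentration of dissolved gas in solution at 8.0 h, in percent of saturation
3. the change that raises the amount of product at 15 h, in percent of the solid substrate charged most ("none" if none brings more than 2 percentage points) (dawn / spring / winter / noon / none)
4. amount of product at 15 h, in percent of the solid substrate charged, after spring

- dawn: doubling the solubility in step 3, all else as stated
- spring: doubling the dissolution coefficient of step 3, all else as stated
- winter: doubling the saturation concentration of gas phase, all else as stated
- noon: doubling the transfer coefficient of step 5, all else as stated

Against the 15 h of this flask, the gas settles quickly: its uptake half-life is 2.31 h. So I freeze the dissolved gas, and I freeze the protic impurity at its charge, since its own half-life by step 2, reckoned with the whole charge of solid substrate in solution, is 38.5 h, longer than the 15 h of the run. I have one change to choose for the next run, and the choice hangs on a single number.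

With gas at saturation, starting material is lost at 0.306 h⁻¹. Feed balanced against loss freezes it at 0.0186 M. Uptake balanced against reaction then freezes the dissolved gas at 0.0359 M, which is 83.4% of saturation. The split, the pseudo-first-order constant towards product divided by the sum of the losses at that gas level, is 40.6%.

The frozen feed is 0.005695 M h⁻¹, so by the end it has delivered 85.4% of the charge, less than the charge. I subtract the frozen starting material and apply the split, which gives a yield of 27.1%.

Winter changes the split itself. Starting material freezes at 0.0136 M, the gas at 0.0751 M, and the split becomes 58.8%, for a yield of 45.3%. Spring offers more feed than the charge holds, so I bound it by the split of the whole charge, 40.6%, which is less than winter's yield. I would charge for winter.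

The forecast gives 27% (24% to 30%), saturation 79% (74% to 84%), winter as the best change, and 34% after spring (30% to 38%), on the ground that “Doubling saturation gives the largest gain”.

The simulation gives 26.0%, saturation 79.1%, and winter as the best change, with a gain of 17 percentage points; spring gives 33.5%.

My split treats the dormant form as a one-way loss, counting the forward rate without the way back. In this flask, striking out the falling back still gives 25.6%, and the backward turnover is 6.2% of the forward one. At the asked time, product over product, quenched substrate and dormant form reads 39.2%, beside my 40.6%. This flask stands at 26.0%, against 62.5% read at 150 h and 36.9% with the path to the dormant form taken away, so the early reading and that path act together in holding the product down.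

For the same flask read at 6.0 h, the frozen feed has delivered 34.2% of the charge, and the frozen starting material and the split then give 6.31%. The simulation gives 6.07%.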